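## Structural features

The target is a bicyclo[3.2.1]oct-2-en-8-one. A cyclopentanone (C8, C1, C7, C6, C5) and a six-membered ring (C8, C1, C2, C3, C4, C5) share the ketone bridge C8 and the two bridgeheads. C1 is an all-carbon quaternary bridgehead carrying the allyl group, and C5 is a fully substituted bridgehead carrying a methoxyl. Five contiguous stereocentres run C4–C5–C6–C7–C1: the C7 methyl is exo (syn to C8), the C6 guaiacyl group is endo and trans to it, and the C4 hydroxyl is anti to C8, on the face crowded by the endo aryl group. The fragile groups are the C2=C3 methyl enol ether (acid), the free phenol (oxidants), the terminal alkene (hydroboration, ozone), the β-hydroxy ketone C4–C5–C8 (retro-aldol) and the bridging ketone. The real difficulty lies in the two neighbouring fully substituted bridgeheads, the absolute control of the C1/C7 pair and the C4 hydroxyl on the hindered face. The key step exploits the position of C5: it is bonded to the C8 carbonyl carbon, to the carbinol C4 and to the benzylic C6, which stands para to a phenolic hydroxyl. One enolisable methoxyacetyl carbon can therefore act as nucleophile twice, toward a para-quinone methide at C6 and toward an aldehyde at C4, and close both rings.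

## Logic of the disconnections

**25 ⇒ 24 ⇒ 23.** The C4–H bond is cut and the carbinol traced to the C4 ketone of 24, then to the C4 epimer 23. The reason is that hydride can only reach C4 of 24 from the face syn to C8, which gives the natural configuration, whereas a ring-forming aldol is expected to give the other. The gain is that C4 need not be controlled during ring formation. The demand is a reduction that picks the conjugated C4 carbonyl over the bridging C8 carbonyl.

**23 ⇒ 20.** C5–C6 and C4–C5 are cut, opening both rings to an acyclic ketone. This removes three stereocentres and leaves only C1 and C7 to be made beforehand. The demands on 20 are as follows.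
- C5 must be the only enolisable carbon.
- C6 must carry a leaving group that a phenoxide can expel.
- C4 must be held cis to C1 on C2=C3. Since methoxy outranks formyl at C3, this is the (E) isomer; reading it as (Z) because the two carbon chains are cis is an error. It is also the less stable isomer, so an open-chain olefination of a C2 aldehyde would give the wrong one.

**20 ⇒ 19 ⇒ 18.** Both carbonyl groups are traced to alcohols and these to the six-membered lactone of 18, in which the C8 oxygen is tied to C4. The ring is the only reliable source of the (E) geometry. The demand is that the benzylic leaving group survives hydride. For this reason the precursor carries an N,N-dimethylcarbamate instead of an acetate: it is the same kind of 1,6-leaving group and is inert to i-Bu2AlH. A second demand is that both alcohols of 19 are oxidised at the same time.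

**18 ⇒ 16 ⇒ 15 ⇒ 12 + 14 (14 ⇒ 13).** C2=C3 is cut by an intramolecular phosphonate olefination and the C8–O ester bond by an esterification. The aldehyde partner is the lactol carbon of 16, whose opening also frees the C6 oxygen for carbamoylation. The demand is that the lactol hydroxyl is masked (12, 15) while the C8 hydroxyl is acylated.

**12 ⇒ 10.** Redox and acetal changes only: the ketone and lactone carbonyls of 10 become the carbinol and the masked aldehyde of 12.

**10 ⇒ 8 + 9 and 8 ⇒ 6 + 7.** C1–allyl and C1–C8 are cut at the α-carbon of a butyrolactone. The lactone ring, with its cis methyl and aryl groups on one face, is the template that sets the quaternary C1 relative to C7. The demand is that the allyl group enters last, because the target needs it trans to the C7 methyl.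

**6 ⇒ 4 ⇒ 3 ⇒ 1 + 2.** The lactone is traced to a 1,4-diol and a terminal alkene, and C6–C7 is cut by a crotyl addition to the aldehyde. This one catalytic step sets the absolute configuration of C7, from which all other centres follow. C6 is set too but is erased in step 13.

## Other disconnections considered

**Alternative 1:** The cut is C6–C7 of the cyclopentanone. In the forward step Et3SiOTf activates the α-methoxy dienone A1, a conrotatory 4π closure joins C6 to C7 with aryl and methyl trans, and Et3SiH reduces the oxyallyl cation at C5 to leave the C8=C1 silyl enol ether A2.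
- In its favour: the five-membered ring and the trans C6/C7 pair come in one step from an achiral open-chain compound through a thermally allowed closure. On this ring it is the better plan, since the chosen route closes it by an enolate mode that the ring-closure rules disfavour.
- Also in its favour: A2 is a regiodefined enolate equivalent at C1, and an electrophile entering anti to the C7 methyl would give the relative configuration the target needs. On relative control the two plans are equal.
- Against it: the sense of conrotation is not controlled, so A2 would be racemic unless a chiral acid is found for this substrate class, whereas the chosen route fixes the absolute configuration in a catalytic crotylation.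
- Against it: the group to be attached at C1 is the sp2 carbon of the same (E)-methoxy-enal arm, so the geometry problem returns in a harder form, and the six-membered ring and the quaternisation of C5 remain.
- Step economy is probably similar; for a single enantiomer the chosen plan is better.

**Alternative 2:** The cut is C1–C2. Anodic oxidation of the silyl enol ether A3 gives a radical cation that is trapped at C1 by the terminal carbon of the pendant α-methoxyvinyl group, and methanol capture at C3 gives the ketal A4.
- In its favour: the hindered bridgehead bond is made by coupling two electron-rich alkenes, and no (E)/(Z) question arises because C2 starts as a methylene. On this point it is better than the chosen plan.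
- Also in its favour: A4 already carries the natural C4 configuration, so the oxidation–reduction at the end of the chosen route would not be needed.
- Against it: A3 holds three oxidisable π systems (enol ether, allyl group, oxygenated arene), so the site of oxidation is uncertain.
- Against it: A3 needs the fully substituted C5, with its methoxyl and C4 side chain, to be built stereoselectively beforehand, which is as hard as the problem the chosen key step solves.
- Against it: after A4 the C3 ketal must lose methanol toward C2 and not toward C4, and two protecting groups must go.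
- The chosen plan makes two ring bonds at once from an easier substrate and is shorter overall.

**Alternative 3:** The cut is C5–C6, made by a 1,2-shift from the bicyclo[2.2.2]octenone A5, in which C6 is bonded to C4. Al(OiPr)3 would promote the α-ketol rearrangement in which C6 migrates to the C5 carbonyl carbon, giving the bicyclo[3.2.1] ketol A6 with the C4 enone carbonyl.
- In its favour: A5 is the kind of adduct a single cycloaddition of a dearomatised phenol delivers, so this is clearly the shortest plan and better than the chosen one in step economy.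
- Also in its favour: the trans C6/C7 pair would come from alkene geometry, no enal geometry has to be made, and the C4 ketone would be reduced as in step 15, so the endgame is equal.
- Against it: the cycloaddition partners are achiral and offer no obvious handle for absolute control, so a single enantiomer would need a resolution or an auxiliary.
- Against it: the direction of the ketol equilibrium must favour A6, and the hindered tertiary bridgehead hydroxyl at C5 must be methylated next to two carbonyl-level carbons.
- Against it: the C8 ketal must be hydrolysed without harming the acid-labile C2=C3 enol ether.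
- For the racemate this plan is better; for the single enantiomer the chosen plan is better.

Key step: step 13

Assumption: 1 (the silyl ether of vanillin) is bought as such; otherwise one silylation precedes step 1.
Remark: C1–C8 denote the atoms of the bicyclic core in every intermediate, and Ar in names stands for 4-[(tert-butyldimethylsilyl)oxy]-3-methoxyphenyl.

## Route

Step 1
Reactants: 1 4-[(tert-butyldimethylsilyl)oxy]-3-methoxybenzaldehyde; 2 (Z)-2-(but-2-en-1-yl)-4,4,5,5-tetramethyl-1,3,2-dioxaborolane
Product: 3 (1R,2S)-1-Ar-2-methylbut-3-en-1-ol (syn)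
Conditions: (R)-3,3′-bis(2,4,6-triisopropylphenyl)-1,1′-binaphthyl-2,2′-diyl hydrogen phosphate (5 mol %), 4 Å sieves, toluene, −30 °C; aq. NaHCO3
Reagents that add atoms: none
Why: Chiral phosphoric acid catalysed crotylboration through a closed chair transition state; the (Z)-boronate gives the syn pair and the (R)-acid should direct addition to the Re face (1R,2S, which fixes C7). The sense is checked by Mosher ester analysis at this stage, and the mirror-image acid is the simple remedy.

Step 2
Reactants: 3 (1R,2S)-1-Ar-2-methylbut-3-en-1-ol
Product: 4 (1R,2S)-1-Ar-2-methylbutane-1,4-diol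
Conditions: 9-borabicyclo[3.3.1]nonane (2.2 equiv), THF, 0 → 23 °C; H2O2, pH 7 phosphate buffer, 0 → 23 °C
Reagents that add atoms: hydrogen peroxide, OO
Why: Anti-Markovnikov hydroboration–oxidation of the terminal alkene; the buffered oxidation spares the aryl silyl ether and no stereocentre is touched.

Step 3
Reactants: 4 (1R,2S)-1-Ar-2-methylbutane-1,4-diol
Product: 6 (4S,5R)-5-Ar-4-methyldihydrofuran-2(3H)-one (cis), via lactol 5 (not isolated)
Conditions: 2,2,6,6-tetramethylpiperidin-1-oxyl (10 mol %), PhI(OAc)2 (2.5 equiv), CH2Cl2, 23 °C
Reagents that add atoms: none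
Why: Oxoammonium oxidation is selective for the primary alcohol; the aldehyde closes to lactol 5, which is oxidised on to the lactone (oxidative lactonisation of a 1,4-diol). The syn diol gives the cis lactone.

Step 4
Reactants: 6 (4S,5R)-5-Ar-4-methyldihydrofuran-2(3H)-one; 7 N,2-dimethoxy-N-methylacetamide
Product: 8 (4S,5R)-5-Ar-3-(2-methoxyacetyl)-4-methyldihydrofuran-2(3H)-one (C3 epimers)
Conditions: LiN(i-Pr)2 (2.2 equiv), THF, −78 °C; 7, −78 → −20 °C; 1 M HCl
Reagents that add atoms: none
Why: Crossed Claisen-type C-acylation of the lithium lactone enolate by a Weinreb amide, whose chelated tetrahedral adduct prevents a second addition; the new C3 centre is enolisable and is fixed in step 5.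

Step 5
Reactants: 8 (4S,5R)-5-Ar-3-(2-methoxyacetyl)-4-methyldihydrofuran-2(3H)-one; 9 methyl prop-2-en-1-yl carbonate
Product: 10 (3S,4S,5R)-5-Ar-3-(2-methoxyacetyl)-4-methyl-3-(prop-2-en-1-yl)dihydrofuran-2(3H)-one (allyl trans to the cis methyl and aryl groups)
Conditions: Pd(PPh3)4 (3 mol %), THF, 23 °C
Reagents that add atoms: none
Why: Tsuji–Trost allylation with zerovalent palladium under neutral conditions gives C-allylation of the β-keto lactone; the enolate meets the π-allyl complex on the face away from the cis 4-methyl and 5-aryl groups, which sets the quaternary C1 with allyl trans to the C7 methyl.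

Step 6
Reactants: 10 (3S,4S,5R)-5-Ar-3-(2-methoxyacetyl)-4-methyl-3-(prop-2-en-1-yl)dihydrofuran-2(3H)-one
Product: 12 1-[(3S,4S,5R)-5-Ar-2-methoxy-4-methyl-3-(prop-2-en-1-yl)tetrahydrofuran-3-yl]-2-methoxyethan-1-ol (mixture at the acetal and carbinol carbons), via hydroxy lactol 11 (not isolated)
Conditions: i-Bu2AlH (3.3 equiv), CH2Cl2, −78 °C; aq. potassium sodium tartrate; then pyridinium p-toluenesulfonate (10 mol %), MeOH, 23 °C
Reagents that add atoms: methanol, CO
Why: i-Bu2AlH reduces the ketone to the carbinol and stops at the lactol for the lactone at −78 °C; acid-catalysed acetalisation then masks only the lactol hydroxyl. Both carbinol epimers serve, since C8 returns to a ketone in step 12.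

Step 7
Reactants: 13 methyl 2-(dimethoxyphosphoryl)-2-methoxyacetate
Product: 14 2-(dimethoxyphosphoryl)-2-methoxyacetic acid
Conditions: LiOH·H2O (1.05 equiv), THF/H2O, 0 °C; then 1 M HCl to pH 2
Reagents that add atoms: lithium hydroxide, [Li+].[OH-]
Why: Saponification of the carboxylic ester is much faster than cleavage of the phosphonate methyl esters (selective ester hydrolysis).

Step 8
Reactants: 12 the methyl acetal carbinol of step 6; 14 2-(dimethoxyphosphoryl)-2-methoxyacetic acid
Product: 15 1-[(3S,4S,5R)-5-Ar-2-methoxy-4-methyl-3-(prop-2-en-1-yl)tetrahydrofuran-3-yl]-2-methoxyethyl 2-(dimethoxyphosphoryl)-2-methoxyacetate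
Conditions: N,N′-diisopropylcarbodiimide (1.5 equiv), 4-(dimethylamino)pyridine (0.2 equiv), CH2Cl2, 0 → 23 °C
Reagents that add atoms: none
Why: Steglich esterification; phosphonoacetic acids acylate hindered secondary alcohols well under carbodiimide activation, and the acetal keeps the lactol oxygen out of the reaction.

Step 9
Reactants: 15 the phosphonoacetate methyl acetal of step 8
Product: 16 1-[(3S,4S,5R)-5-Ar-2-hydroxy-4-methyl-3-(prop-2-en-1-yl)tetrahydrofuran-3-yl]-2-methoxyethyl 2-(dimethoxyphosphoryl)-2-methoxyacetate
Conditions: AcOH/H2O/THF (4:2:1), 45 °C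
Reagents that add atoms: water, O
Why: Mild aqueous acid hydrolysis of the furanosidic methyl acetal; the aryl silyl ether, the phosphonate and the ester tolerate these conditions.

Step 10
Reactants: 16 the phosphonoacetate lactol of step 9
Product: 18 (1R,2S)-1-Ar-2-[(5R)-3-methoxy-6-(methoxymethyl)-2-oxo-5-(prop-2-en-1-yl)-5,6-dihydro-2H-pyran-5-yl]propyl N,N-dimethylcarbamate (epimers at the ring carbon bearing the methoxymethyl group), via hydroxy lactone 17 (not isolated)
Conditions: NaH (2.5 equiv), THF (0.02 M), 0 → 23 °C; then Me2NCOCl (1.5 equiv), 0 → 23 °C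
Reagents that add atoms: dimethylcarbamoyl chloride, CN(C)C(=O)Cl
Why: Intramolecular Horner–Wadsworth–Emmons olefination: base opens the lactol to the aldehyde, and closure to the six-membered lactone can only form C2=C3 with C1 and C4 cis, the (E)-enol ether geometry that an open-chain olefination would not give. The benzylic alkoxide freed by the lactol opening is carbamoylated in the same flask.

Step 11
Reactants: 18 the carbamate lactone of step 10
Product: 19 (2E,4R)-4-{(1R,2S)-1-Ar-1-[(dimethylcarbamoyl)oxy]propan-2-yl}-4-(1-hydroxy-2-methoxyethyl)-2-methoxyhepta-2,6-dien-1-ol (carbinol epimers)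
Conditions: i-Bu2AlH (3.5 equiv), CH2Cl2, −78 → −40 °C; aq. potassium sodium tartrate
Reagents that add atoms: none
Why: 1,2-Reduction of the unsaturated lactone to the diol with retention of the ring-made alkene geometry; an N,N-dialkylcarbamate and the aryl silyl ether are inert to i-Bu2AlH at this temperature, which an acetate would not be.

Step 12
Reactants: 19 the diol of step 11
Product: 20 (2E,4R)-4-{(1R,2S)-1-Ar-1-[(dimethylcarbamoyl)oxy]propan-2-yl}-2-methoxy-4-(2-methoxyacetyl)hepta-2,6-dienal
Conditions: (COCl)2 (4 equiv), Me2SO (8 equiv), CH2Cl2, −78 °C; Et3N (12 equiv), −78 → 0 °C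
Reagents that add atoms: none
Why: Swern oxidation: both alcohols become alkoxysulfonium salts before the base is added, so no hydroxy-aldehyde is free to close to a lactol and be oxidised back to a lactone. The two C8 epimers converge and the (E) geometry is kept.

Step 13
Reactants: 20 the keto-enal of step 12
Product: 23 (1R,4R,5R,6S,7R)-4-hydroxy-6-(4-hydroxy-3-methoxyphenyl)-3,5-dimethoxy-7-methyl-1-(prop-2-en-1-yl)bicyclo[3.2.1]oct-2-en-8-one (C4 epimer of the target), via para-quinone methide 21 (not isolated), via cyclopentanone 22 (not isolated)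
Conditions: Bu4NF (1.1 equiv), THF (0.01 M), −40 °C; then Cs2CO3 (2 equiv), −40 → 0 °C; aq. NH4Cl
Reagents that add atoms: none
Why: Proposed new method: fluoride cleaves the aryl silyl ether and the phenoxide expels dimethylcarbamate by 1,6-elimination to give para-quinone methide 21, after which carbonate enolises the ketone toward C5, its only α-carbon with hydrogen (C1 is quaternary, the enal has none), and this one carbon adds to the methide carbon C6 (1,6-conjugate addition, rearomatising the arene, giving 22) and then, through its last hydrogen, to the C4 aldehyde (aldol). The closest known reactions are the 1,6-addition of enolates to para-quinone methides released by fluoride from silylated 4-hydroxybenzyl esters or carbamates and the intramolecular aldol addition; their coupling through a single carbon in one flask has no direct model. The five-membered ring closes 5-exo-trig at the methide but enolendo at the ketone, a mode that the ring-closure rules for enolates rate as unfavourable; it is expected to proceed because the methide is an unusually strong and unhindered acceptor with an early transition state, as in the equally enolendo aldol closure of 1,4-diketones to cyclopentenones. The six-membered ring closes 6-(enolendo)-exo-trig, a favoured mode, and only because the ring-made (E)-enal holds C4 cis to C1. C6 is planar in 21, so its configuration in 20 is lost, and the new C6 centre should form with aryl trans to the C7 methyl to avoid eclipsing in the five-membered transition state. C5 can only become a cis bridge because the ketone and the enal arm sit on the same carbon C1, whose relation to C7 was fixed in step 5. C4 should form with its oxygen turned toward the cation-bridged C8 enolate oxygen (closed aldol transition state, and the reversible aldol favours the same isomer), i.e. hydroxyl syn to C8, the 4-epimer that steps 14 and 15 correct. The step needs carbon rather than oxygen attack on the methide and conjugate addition before any aldol–dehydration; the first follows from the five-ring geometry, the second is helped by releasing the methide with fluoride at −40 °C before the base is added, and once C5 carries C6 its single hydrogen is used by the aldol so that water cannot be lost.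

Step 14
Reactants: 23 the C4 epimer of the target
Product: 24 (1R,5S,6S,7R)-6-(4-hydroxy-3-methoxyphenyl)-3,5-dimethoxy-7-methyl-1-(prop-2-en-1-yl)bicyclo[3.2.1]oct-2-ene-4,8-dione (locants of the target kept)
Conditions: MnO2 (activated, 20 equiv), CH2Cl2, 23 °C
Reagents that add atoms: none
Why: MnO2 oxidises the allylic C4 carbinol selectively (allylic alcohol oxidation) and is mild enough for a free guaiacol-type phenol; the C4 centre is erased on purpose.

Step 15
Reactants: 24 the 4,8-dione of step 14
Product: 25 (1R,4S,5R,6S,7R)-4-hydroxy-6-(4-hydroxy-3-methoxyphenyl)-3,5-dimethoxy-7-methyl-1-(prop-2-en-1-yl)bicyclo[3.2.1]oct-2-en-8-one (target)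
Conditions: NaBH4 (1 equiv), CeCl3·7H2O (1.2 equiv), MeOH, −78 °C
Reagents that add atoms: none
Why: Luche reduction: CeCl3 favours 1,2-reduction of the conjugated C4 ketone over the bridging C8 ketone, which lies between two fully substituted carbons. Hydride should come from the face syn to C8 because the endo aryl group at C6 blocks the other face, giving the 4S carbinol with hydroxyl anti to C8.

## Compound list

1 | 4-[(tert-butyldimethylsilyl)oxy]-3-methoxybenzaldehyde | O=Cc1ccc(O[Si](C)(C)C(C)(C)C)c(OC)c1 | starting material
2 | (Z)-2-(but-2-en-1-yl)-4,4,5,5-tetramethyl-1,3,2-dioxaborolane | C/C=C\CB1OC(C)(C)C(C)(C)O1 | starting material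
3 | (1R,2S)-1-Ar-2-methylbut-3-en-1-ol | C=C[C@H](C)[C@@H](O)c1ccc(O[Si](C)(C)C(C)(C)C)c(OC)c1 | intermediate
4 | (1R,2S)-1-Ar-2-methylbutane-1,4-diol | OCC[C@H](C)[C@@H](O)c1ccc(O[Si](C)(C)C(C)(C)C)c(OC)c1 | intermediate
5 | (4S,5R)-5-Ar-4-methyltetrahydrofuran-2-ol (anomers) | OC1C[C@H](C)[C@H](c2ccc(O[Si](C)(C)C(C)(C)C)c(OC)c2)O1 | intermediate
6 | (4S,5R)-5-Ar-4-methyldihydrofuran-2(3H)-one | O=C1C[C@H](C)[C@H](c2ccc(O[Si](C)(C)C(C)(C)C)c(OC)c2)O1 | intermediate
7 | N,2-dimethoxy-N-methylacetamide | COCC(=O)N(C)OC | starting material
8 | (4S,5R)-5-Ar-3-(2-methoxyacetyl)-4-methyldihydrofuran-2(3H)-one (C3 epimers) | COCC(=O)C1C(=O)O[C@@H](c2ccc(O[Si](C)(C)C(C)(C)C)c(OC)c2)[C@H]1C | intermediate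
9 | methyl prop-2-en-1-yl carbonate | C=CCOC(=O)OC | starting material
10 | (3S,4S,5R)-5-Ar-3-(2-methoxyacetyl)-4-methyl-3-(prop-2-en-1-yl)dihydrofuran-2(3H)-one | C=CC[C@]1(C(=O)COC)C(=O)O[C@@H](c2ccc(O[Si](C)(C)C(C)(C)C)c(OC)c2)[C@H]1C | intermediate
11 | (3S,4S,5R)-5-Ar-3-(1-hydroxy-2-methoxyethyl)-4-methyl-3-(prop-2-en-1-yl)tetrahydrofuran-2-ol (mixture at C2 and the carbinol carbon) | C=CC[C@]1(C(O)COC)C(O)O[C@@H](c2ccc(O[Si](C)(C)C(C)(C)C)c(OC)c2)[C@H]1C | intermediate
12 | 1-[(3S,4S,5R)-5-Ar-2-methoxy-4-methyl-3-(prop-2-en-1-yl)tetrahydrofuran-3-yl]-2-methoxyethan-1-ol (mixture at C2 and the carbinol carbon) | C=CC[C@]1(C(O)COC)C(OC)O[C@@H](c2ccc(O[Si](C)(C)C(C)(C)C)c(OC)c2)[C@H]1C | intermediate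
13 | methyl 2-(dimethoxyphosphoryl)-2-methoxyacetate | COC(C(=O)OC)P(=O)(OC)OC | starting material
14 | 2-(dimethoxyphosphoryl)-2-methoxyacetic acid | COC(C(=O)O)P(=O)(OC)OC | intermediate
15 | 1-[(3S,4S,5R)-5-Ar-2-methoxy-4-methyl-3-(prop-2-en-1-yl)tetrahydrofuran-3-yl]-2-methoxyethyl 2-(dimethoxyphosphoryl)-2-methoxyacetate | C=CC[C@]1(C(COC)OC(=O)C(OC)P(=O)(OC)OC)C(OC)O[C@@H](c2ccc(O[Si](C)(C)C(C)(C)C)c(OC)c2)[C@H]1C | intermediate
16 | 1-[(3S,4S,5R)-5-Ar-2-hydroxy-4-methyl-3-(prop-2-en-1-yl)tetrahydrofuran-3-yl]-2-methoxyethyl 2-(dimethoxyphosphoryl)-2-methoxyacetate | C=CC[C@]1(C(COC)OC(=O)C(OC)P(=O)(OC)OC)C(O)O[C@@H](c2ccc(O[Si](C)(C)C(C)(C)C)c(OC)c2)[C@H]1C | intermediate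
17 | (5R)-5-[(1R,2S)-1-Ar-1-hydroxypropan-2-yl]-3-methoxy-6-(methoxymethyl)-5-(prop-2-en-1-yl)-5,6-dihydro-2H-pyran-2-one (C6 epimers) | C=CC[C@]1(C=C(OC)C(=O)OC1COC)[C@H](C)[C@@H](O)c1ccc(O[Si](C)(C)C(C)(C)C)c(OC)c1 | intermediate
18 | (1R,2S)-1-Ar-2-[(5R)-3-methoxy-6-(methoxymethyl)-2-oxo-5-(prop-2-en-1-yl)-5,6-dihydro-2H-pyran-5-yl]propyl N,N-dimethylcarbamate (C6 epimers of the pyranone) | C=CC[C@]1(C=C(OC)C(=O)OC1COC)[C@H](C)[C@@H](OC(=O)N(C)C)c1ccc(O[Si](C)(C)C(C)(C)C)c(OC)c1 | intermediate
19 | (2E,4R)-4-{(1R,2S)-1-Ar-1-[(dimethylcarbamoyl)oxy]propan-2-yl}-4-(1-hydroxy-2-methoxyethyl)-2-methoxyhepta-2,6-dien-1-ol (carbinol epimers) | C=CC[C@](C(O)COC)(/C=C(\CO)OC)[C@H](C)[C@@H](OC(=O)N(C)C)c1ccc(O[Si](C)(C)C(C)(C)C)c(OC)c1 | intermediate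
20 | (2E,4R)-4-{(1R,2S)-1-Ar-1-[(dimethylcarbamoyl)oxy]propan-2-yl}-2-methoxy-4-(2-methoxyacetyl)hepta-2,6-dienal | C=CC[C@](C(=O)COC)(/C=C(\C=O)OC)[C@H](C)[C@@H](OC(=O)N(C)C)c1ccc(O[Si](C)(C)C(C)(C)C)c(OC)c1 | intermediate
21 | (2E,4R)-2-methoxy-4-(2-methoxyacetyl)-4-[(2R)-1-(3-methoxy-4-oxocyclohexa-2,5-dien-1-ylidene)propan-2-yl]hepta-2,6-dienal | C=CC[C@](C(=O)COC)(/C=C(\C=O)OC)[C@H](C)C=C1C=CC(=O)C(OC)=C1 | intermediate
22 | (2E)-3-[(1R,4S,5R)-4-(4-hydroxy-3-methoxyphenyl)-3-methoxy-5-methyl-2-oxo-1-(prop-2-en-1-yl)cyclopentyl]-2-methoxyprop-2-enal (C3 epimers of the ring) | C=CC[C@@]1(/C=C(\C=O)OC)C(=O)C(OC)[C@H](c2ccc(O)c(OC)c2)[C@H]1C | intermediate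
23 | (1R,4R,5R,6S,7R)-4-hydroxy-6-(4-hydroxy-3-methoxyphenyl)-3,5-dimethoxy-7-methyl-1-(prop-2-en-1-yl)bicyclo[3.2.1]oct-2-en-8-one | C=CC[C@@]12C=C(OC)[C@@H](O)[C@@](OC)(C1=O)[C@H](c1ccc(O)c(OC)c1)[C@H]2C | intermediate
24 | (1R,5S,6S,7R)-6-(4-hydroxy-3-methoxyphenyl)-3,5-dimethoxy-7-methyl-1-(prop-2-en-1-yl)bicyclo[3.2.1]oct-2-ene-4,8-dione | C=CC[C@@]12C=C(OC)C(=O)[C@@](OC)(C1=O)[C@H](c1ccc(O)c(OC)c1)[C@H]2C | intermediate
25 | (1R,4S,5R,6S,7R)-4-hydroxy-6-(4-hydroxy-3-methoxyphenyl)-3,5-dimethoxy-7-methyl-1-(prop-2-en-1-yl)bicyclo[3.2.1]oct-2-en-8-one | C=CC[C@@]12C=C(OC)[C@H](O)[C@@](OC)(C1=O)[C@H](c1ccc(O)c(OC)c1)[C@H]2C | target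

## Step count and least certain steps

Total step count: 15. Longest linear sequence: 14 (steps 1–6 and 8–15; step 7 is a one-step side branch).

**Step 13 (key step).** The most likely failure is that the favoured six-ring aldol closes first and the resulting β-hydroxy ketone, whose C5 still bears a hydrogen, loses water irreversibly. The methide may also tautomerise to the propenylphenol before the slower five-ring closure occurs. The fallback separates the two bond formations, each a known reaction, so that no aldehyde is present while the methide is consumed. It sets out from 19. The primary allylic hydroxyl is silylated with Et3SiCl and imidazole to the mono(triethylsilyl) ether F1. The C8 carbinol is oxidised with Dess–Martin periodinane to the ketone F2. Bu4NF (2.5 equiv) with Cs2CO3 then triggers the 1,6-addition alone and removes the allylic silyl group, giving the cyclopentanone allylic alcohol F3. MnO2 oxidises F3 to 22, now isolated, and 1,8-diazabicyclo[5.4.0]undec-7-ene closes the aldol to 23, where the route is rejoined.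

**Step 10.** The likely failure is migration of the phosphonoacetyl group to the alkoxide freed by lactol opening, or slow opening of the hindered lactol, so that the wrong ring or no ring forms. The fallback sets out from 11, obtained by stopping step 6 after the aluminium work-up. It is olefinated intermolecularly with the anion of 13 (NaH, THF) to the open-chain enoate F4 as a mixture of alkene isomers. Irradiation with a trace of camphorsulfonic acid interconverts the isomers, and the one with C1 and the ester cis is drained by lactonisation to 17. Carbamoylation as in step 10 gives 18.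

**Step 12.** The likely failure is incomplete activation of the hindered C8 carbinol, so that a hydroxy-enal closes to a lactol and is oxidised back to the lactone, or attack of the chlorosulfonium reagent on the enol ether. The fallback sets out from 19 and passes through the triethylsilyl ether F1 and the ketone F2 described above. Pyridinium p-toluenesulfonate in methanol removes the silyl group to give the keto alcohol F5, which may rest as its hemiketal. MnO2 oxidises only the open allylic alcohol and so funnels the material to 20.

**Step 14.** The likely failure is oxidation of the free phenol (radical coupling or methide formation at the benzylic C6–H) competing with the slow oxidation of the hindered carbinol. The fallback sets out from 23. The phenol is silylated with tert-butyldimethylsilyl chloride and imidazole to the silyl ether F6. Dess–Martin periodinane gives the dione silyl ether F7, and Bu4NF buffered with acetic acid returns 24.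

**Step 15.** The likely failure is partial reduction of the strained C8 ketone, or too small a facial preference at C4. The fallback replaces substrate control by reagent control: transfer hydrogenation of 24 with RuCl(p-cymene)(TsDPEN), where TsDPEN is N-(p-toluenesulfonyl)-1,2-diphenylethane-1,2-diamine in the enantiomer matched to the 4S carbinol, in HCO2H/Et3N. This catalyst type reduces conjugated ketones and leaves hindered dialkyl ketones and alkenes alone. It leads directly to 25 and makes no new compound.

## Further compounds

F1 | step 13 | (2E,4R)-4-{(1R,2S)-1-Ar-1-[(dimethylcarbamoyl)oxy]propan-2-yl}-4-(1-hydroxy-2-methoxyethyl)-2-methoxy-1-[(triethylsilyl)oxy]hepta-2,6-diene | C=CC[C@](C(O)COC)(/C=C(\CO[Si](CC)(CC)CC)OC)[C@H](C)[C@@H](OC(=O)N(C)C)c1ccc(O[Si](C)(C)C(C)(C)C)c(OC)c1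
F2 | step 13 | (4E,3R)-3-{(1R,2S)-1-Ar-1-[(dimethylcarbamoyl)oxy]propan-2-yl}-1,5-dimethoxy-3-(prop-2-en-1-yl)-6-[(triethylsilyl)oxy]hex-4-en-2-one | C=CC[C@](C(=O)COC)(/C=C(\CO[Si](CC)(CC)CC)OC)[C@H](C)[C@@H](OC(=O)N(C)C)c1ccc(O[Si](C)(C)C(C)(C)C)c(OC)c1
F3 | step 13 | (2R,3R,4S)-4-(4-hydroxy-3-methoxyphenyl)-2-[(1E)-3-hydroxy-2-methoxyprop-1-en-1-yl]-5-methoxy-3-methyl-2-(prop-2-en-1-yl)cyclopentan-1-one (C5 epimers) | C=CC[C@@]1(/C=C(\CO)OC)C(=O)C(OC)[C@H](c2ccc(O)c(OC)c2)[C@H]1C
F4 | step 10 | methyl (4R)-4-[(1R,2S)-1-Ar-1-hydroxypropan-2-yl]-4-(1-hydroxy-2-methoxyethyl)-2-methoxyhepta-2,6-dienoate (alkene isomers) | C=CC[C@](C(O)COC)(C=C(OC)C(=O)OC)[C@H](C)[C@@H](O)c1ccc(O[Si](C)(C)C(C)(C)C)c(OC)c1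
F5 | step 12 | (4E,3R)-3-{(1R,2S)-1-Ar-1-[(dimethylcarbamoyl)oxy]propan-2-yl}-6-hydroxy-1,5-dimethoxy-3-(prop-2-en-1-yl)hex-4-en-2-one | C=CC[C@](C(=O)COC)(/C=C(\CO)OC)[C@H](C)[C@@H](OC(=O)N(C)C)c1ccc(O[Si](C)(C)C(C)(C)C)c(OC)c1
F6 | step 14 | (1R,4R,5R,6S,7R)-6-Ar-4-hydroxy-3,5-dimethoxy-7-methyl-1-(prop-2-en-1-yl)bicyclo[3.2.1]oct-2-en-8-one | C=CC[C@@]12C=C(OC)[C@@H](O)[C@@](OC)(C1=O)[C@H](c1ccc(O[Si](C)(C)C(C)(C)C)c(OC)c1)[C@H]2C
F7 | step 14 | (1R,5S,6S,7R)-6-Ar-3,5-dimethoxy-7-methyl-1-(prop-2-en-1-yl)bicyclo[3.2.1]oct-2-ene-4,8-dione | C=CC[C@@]12C=C(OC)C(=O)[C@@](OC)(C1=O)[C@H](c1ccc(O[Si](C)(C)C(C)(C)C)c(OC)c1)[C@H]2C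
F0 | step 15 | none | none
A1 | alternative 1 | (1Z,4E)-1-{4-[(tert-butyldimethylsilyl)oxy]-3-methoxyphenyl}-2-methoxy-4-(prop-2-en-1-yl)hexa-1,4-dien-3-one | C/C=C(CC=C)/C(=O)/C(OC)=C/c1ccc(O[Si](C)(C)C(C)(C)C)c(OC)c1
A2 | alternative 1 | C8 triethylsilyl enol ether of 2-allyl-5-methoxy-3-methyl-4-arylcyclopentanone | C=CCC1=C(O[Si](CC)(CC)CC)[C@H](OC)[C@H](c2ccc(O[Si](C)(C)C(C)(C)C)c(OC)c2)[C@H]1C
A3 | alternative 2 | C8 trimethylsilyl enol ether (silyl group assumed) of the 2-allyl-5-methoxy-3-methyl-4-arylcyclopentanone carrying the 1-silyloxy-2-methoxyallyl arm at C5, aryl as pivalate | C=CCC1=C(O[Si](C)(C)C)[C@](OC)([C@@H](O[Si](C)(C)C(C)(C)C)C(OC)=C)[C@H](c2ccc(OC(=O)C(C)(C)C)c(OC)c2)[C@H]1C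
A4 | alternative 2 | bicyclo[3.2.1]octan-8-one with C3 dimethyl ketal, C4 silyl ether and aryl pivalate | C=CC[C@@]12CC(OC)(OC)[C@H](O[Si](C)(C)C(C)(C)C)[C@@](OC)(C1=O)[C@H](c1ccc(OC(=O)C(C)(C)C)c(OC)c1)[C@H]2C
A5 | alternative 3 | bridgehead-hydroxy bicyclo[2.2.2]octenone (C1 allyl bridgehead, C4 hydroxy bridgehead bonded to C6, C5 ketone, C8 dimethyl ketal) | C=CC[C@@]12C=C(OC)[C@@](O)(C(=O)C1(OC)OC)[C@H](c1ccc(O[Si](C)(C)C(C)(C)C)c(OC)c1)[C@H]2C
A6 | alternative 3 | C5-hydroxy bicyclo[3.2.1]oct-2-en-4-one with C8 dimethyl ketal | C=CC[C@@]12C=C(OC)C(=O)[C@@](O)(C1(OC)OC)[C@H](c1ccc(O[Si](C)(C)C(C)(C)C)c(OC)c1)[C@H]2C
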